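Late in the elm run, the flask asked about, the readings barely move: at 144 h the target stands at 30.4% and the starting material at 2.7%, with 66.9% of the charge in neither.

in all of them: starting material 0.40 M; catalyst 2.5 mol%
- elm: reagent 2 equiv; temperature 0 °C; the very flask that is asked about, followed so far
- cedar: reagent 2 equiv; temperature −15 °C; run made earlier
- flask: reagent 2.00 equiv; temperature 0 °C; time 8.0 d

| run | time / h | target / % | starting material / % |
|---|---|---|---|
| elm | 30.0 | 36.6 | 26.5 |
| elm | 60.0 | 34.5 | 13.0 |
| elm | 96.0 | 31.7 | 5.7 |
| elm | 120 | 30.8 | 3.0 |
| elm | 144 | 30.4 | 2.7 |
| cedar | 60.0 | 31.8 | 46.9 |
| cedar | 120 | 40.6 | 31.2 |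
| cedar | 192 | 40.2 | 20.6 |
| cedar | 240 | 36.7 | 14.5 |
| cedar | 288 | 32.9 | 11.5 |

(standard deviation of a reading: 0.5 percentage points)

- blue: at 8.0 d take out 90% of the target then present, then wait 2.5 d
- ochre: at 8.0 d add catalyst, 100% of the amount charged, then wait 2.5 d
- red: at 8.0 d raise the temperature by 25 K, then wait 2.5 d
- amber: at 8.0 d add reagent, 50.0% of the amount charged, then wait 2.5 d
- grey: change nothing and wait 2.5 d more

- target, in percent of the starting material first charged, at 8.0 d
- which option adds most target ("none" when 2 percentage points or less is all one gets) (blue / ochre / red / amber / grey / none)
- target present, with what was taken out counted in, in percent of the starting material first charged, after red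
- target present, with what was taken out counted in, in percent of the starting material first charged, after amber

- removed target is counted in
- the numbers in the tables scatter by 0.5 percentage points (one standard deviation)
- additions bring no volume worth counting

Is elm stopping for want of starting material, or at a balance? At its last reading the target is 31.2% of what has left the starting material; we call this the late share s.

Does s stay put? We would expect a one-way loss of target to run faster when warmer. Yet the fall of target over the last 48.0 h of the colder cedar run, 3.8 percentage points, is larger than the fall of 1.3 points over the last 48.0 h of elm. So we read elm as nearing an equilibrium with something unseen. Cedar's share, 37.2%, is still falling by 5.7 points per reading, and one more such step brings it to 31.4%, about elm's s. If cedar's share goes on falling past that point, we take it that warming raises the share.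

What does that give in elm? A correction remains: the starting material still there adds s times itself, 0.84 points, so we reckon 31.2% at 8.0 d. A balance also refills what is taken, so blue should gain the amount removed times the non-target part, 68.8%, which is 19 points. Ochre, amber and grey should leave s where it is. Red beats blue if the warmed share passes 50.2%, and neither run was made above 0 °C, so we leave that open.

The forecast gave 29.9%, chose none, and put red at 29% and amber at 29.6%, holding that “removal recovers nothing new”.

The simulation gives 29.6% and best red. Red adds 50 points, reaching 79.8%; blue adds 18 points, ochre −0.21 points, amber −0.081 points, reaching 29.6%, and grey −0.16 points.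

    starting material + catalyst ⇌ catalyst + intermediate (K = 0.530, k = 120 L mol⁻¹ h⁻¹, Ea = 53.0 kJ mol⁻¹, ΔH = 22.0 kJ mol⁻¹)
    reagent + catalyst + intermediate → catalyst + target (k = 14.0 L² mol⁻² h⁻¹, Ea = 39.0 kJ mol⁻¹)
    target + catalyst ⇌ isomer of the product + catalyst, rate k3*[catalyst]*[target] forward; the back reaction follows from the equilibrium constant (K = 2.40, k = 3.50 L mol⁻¹ h⁻¹, Ea = 72.0 kJ mol⁻¹, ΔH = −61.0 kJ mol⁻¹)
    (constants at 0 °C)

The forecast and the flask part at red, which lifts the target to 79.8% by shifting a balance, as under thermodynamic control. The reaction of target to isomer of the product, both ways, is the main reason this flask holds 29.6% of target at 8.0 d: the run without it holds 98.7%. Part of red's gain is the reverse step, isomer of the product to target: the run without it brings −1.7 points from red instead of 50 points. The neighbour charged with 0.500 equiv of reagent keeps 8.5% of its reagent, so 45.8% of the charged starting material has passed the reagent step, and s gives 14.3% target there. The computed neighbour holds 14.3%.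

The runs are calculated for an exercise, noise included.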